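Take Wednesday's run and Sunday's run, and before you weigh out Sub2 for the next flask, ask what the extra solid bought. At 2.5 min, Wednesday's run, charged with 10 mM, stood at 27.1% of its charge, which is 2.71 mM of Pdt. Sunday's run, charged with 15 mM, stood at 19.0%, which is 2.85 mM. Divide Sunday's mean rate by Wednesday's over that same time and the time drops out: the rate grew by a factor of 1.05 while the charge grew by 1.50. The logarithm of the first factor over the logarithm of the second gives 0.124. Call this the charge response, the apparent order in the charge: the power of the charge that shows up in the amount of Pdt.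

the same everywhere: Ctl 0.20 mM

| run | Sub2 | remark | time |
|---|---|---|---|
| Wednesday's | 10 mM | run made earlier |  |
| Sunday's | 15 mM | run made earlier |  |
| flask | 20 mM |  | 2.5 min |

| run | time / min | Pdt / % |
|---|---|---|
| Wednesday's | 0.200 | 1.3 |
| Wednesday's | 0.333 | 2.1 |
| Wednesday's | 0.500 | 3.8 |
| Wednesday's | 0.667 | 6.8 |
| Wednesday's | 1.00 | 11.9 |
| Wednesday's | 1.50 | 17.6 |
| Wednesday's | 2.50 | 27.1 |
| Sunday's | 0.333 | 1.0 |
| Sunday's | 0.667 | 5.2 |
| Sunday's | 1.00 | 8.0 |
| Sunday's | 1.33 | 11.6 |
| Sunday's | 2.00 | 16.1 |
| Sunday's | 2.50 | 19.0 |

(readings scatter by 0.5 percentage points)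

- the earlier runs were read with a standard deviation of 0.5 percentage points
- at the start none of Sub2 is in solution

- cedar: doubling the solubility of Sub2, all else as stated
- elm: doubling the dissolution coefficient of Sub2, all else as stated
- ash: doubling the amount of Ctl, all else as stated

- Pdt at 2.5 min, in percent of the Sub2 charged
- the change that raises the amount of Pdt at 2.5 min, in percent of the Sub2 charged most ("none" if none brings more than 2 percentage points) (cedar / elm / ash / none)
- amount of Pdt at 2.5 min, in percent of the Sub2 charged, after elm

The response is less than 0.5, and it is a reading with a scatter of 0.5 percentage points behind it, so take it as small, not as exact. Carried from Sunday's run to the 20 mM of the flask, it gives me 2.95 mM, or 14.8% of the charge. My decision for the next run is therefore to add no Sub2 beyond the recipe.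

The forecast gives 14.5%, a little less than my figure. It names cedar as the best change and expects 16% after elm, on the ground that “Undissolved solid is holding the dissolved Sub2 near a fixed level”.

The flask gives 13.8%; cedar brings 13 points, and elm gives 15.6%.

    Sub + Ctl → Int (k = 38.0 /M/s)
    Int → Ctl + Pdt (k = 2.90 /s)
    Sub2 ⇌ Sub, rate k3*(cs3 - [Sub]) while solid is left; crystals form when [Sub] > cs3 (solubility = 6.10 mM, k = 0.0400 /s)
    Ctl + Pdt → Ctl + Sid (k = 49.0 /M/s)

The charge response of 0.124 carried Sunday's reading to 2.95 mM, and the flask holds 2.76 mM of Pdt. That amount is 18.4% of Sunday's charge, a gap of 0.6 points from Sunday's reading of 19.0% against a scatter of 0.5 points, so the readings do not tell the flask's Pdt apart from Sunday's. Taken on Ctl, the same ratio of logarithms between the flask and the neighbour with 0.080 mM of Ctl, which gives 8.14%, is 0.576. In the flask at 0.611 min, Pdt has a half-life of 1.2 min by the step that turns it into Sid, shorter than the 2.5 min of the run. At 2.50 min the flask holds 13.8% as Pdt beside 9.98% as Sid.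

(The runs stem from a simulated flask on assumed constants.)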